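I wanted to know how much target stands at the end of this flask's time, and which change lifts it.

1. the target standing at 10 d, as a percentage of the substrate charged
2. the change that raises the amount of target at 10 d, in percent of the substrate charged most ("none" if none brings more than 2 percentage points) (east / south / none)
3. amount of target at 10 d, in percent of the substrate charged, after east

| flask | substrate | reagent in the second phase | remark | time | volume of the second phase over the first |
|---|---|---|---|---|---|
| Thursday's | 0.050 M | 0.30 M | run made earlier |  |  |
| flask | 0.050 M | 0.200 M |  | 10 d | 1.0 |

Thursday's run (percent of the substrate charged)

| time / d | target / % | substrate / % |
|---|---|---|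
| 0.417 | 41.2 | 58.9 |
| 0.833 | 54.8 | 43.8 |
| 1.25 | 64.1 | 35.7 |
| 1.67 | 69.2 | 32.5 |
| 2.00 | 71.7 | 28.3 |
| 2.50 | 74.7 | 26.3 |
| 3.00 | 76.9 | 23.8 |

(scatter of a reading: 0.5 percentage points)

- in the second phase: reagent in the second phase; everything else is in the first
- charges count per volume of the first phase; a concentration in a rate is the amount of a species over the volume of its own phase; every rate counts per litre of the first phase
- steps thought possible: reagent in the reaction phase <-> reagent in the second phase; substrate + reagent in the reaction phase -> target; reagent in the reaction phase <-> dormant form; 2 reagent in the reaction phase -> self-condensation product
- the earlier runs hold the two phases in the same ratio of volumes as the flask asked about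

I read Thursday's run at both ends. Over the first interval the substrate's pseudo-first-order time constant came to 0.788 d, but between 1.25 d and 3.00 d it was 4.32 d, much longer, so I took the reagent to be consuming itself in pairs, which in my reckoning makes that time constant grow in a straight line. Joining the two ends gave, as readings of Thursday's run, two times: the substrate's time constant at the start, 0.404 d, and the reagent's life, the time in which the line doubles, 0.219 d. Their ratio, the reach, 0.543, is how many substrate time constants one reagent life holds, and on that straight line the fraction of substrate left is (1 + time/life) to the power minus reach. I assumed both times lengthen as the reagent charge falls while the reach stays put, so this flask's life is 0.329 d, and I reckoned 84.6 % of target.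

The forecast gave 85 %, a little above my figure, chose south, and put east at 85.5 %, reading “second-order self-condensation with fast phase transfer”.

The flask gave 82.8 %, with south adding 7.7 percentage points and east changing the target by −0.12 points to 82.7 %, so the forecast stands.

    reagent in the reaction phase ⇌ reagent in the second phase, rate k1*([reagent in the reaction phase] - [reagent in the second phase]/K1) per volume of the first phase (partition coefficient = 0.400, kL = 1.40 /h)
    substrate + reagent in the reaction phase → target (k = 0.600 /M/h)
    reagent in the reaction phase ⇌ dormant form (K = 0.760, k = 1.30 /h)
    2 reagent in the reaction phase → self-condensation product (k = 0.900 /M/h)

In this flask at 0.00986 d, self-condensation used the reagent in the reaction phase 5.1 times as fast as the target step. The same flask read at 4.0 d comes to 75.3 % by the reach of 0.543, and it stood at 73.6 %.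

The earlier runs and the new flask come from a simulation for an exercise, and the scatter is random.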